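The data are calculated on assumed constants, and the scatter is random.

How much target will Wednesday's flask hold at 25 min, and would more gas raise it? Its readings stop at 12.0 min, so we need a rule that carries them forward.

| flask | substrate | gas phase | remark | time |
|---|---|---|---|---|
| Wednesday's | 20 mM | 1.2 mM (held) | the very flask that is asked about, followed so far |  |
| Thursday's | 30 mM | 1.2 mM (held) | run made earlier |  |
| flask | 20 mM | 1.2 mM (held) |  | 25 min |

- Wednesday's (time / min: target / %, substrate / %): 0.667: 3.4, 96.3; 2.00: 10.4, 89.0; 4.00: 14.2, 81.8; 5.00: 17.2, 80.8; 8.00: 17.4, 73.8; 10.0: 17.2, 70.2; 12.0: 16.6, 68.0
- Thursday's (time / min: target / %, substrate / %): 1.33: 6.0, 94.4; 3.00: 11.6, 88.0; 4.00: 13.2, 85.7; 6.00: 16.6, 80.9; 8.00: 16.3, 77.3; 10.0: 15.8, 73.6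

(scatter of a reading: 0.5 percentage points)

1. target at 25 min, in percent of the substrate charged
2. the change that raises the amount of target at 25 min, in percent of the substrate charged most ("none" if none brings more than 2 percentage points) (autumn / spring / none)
3. amount of target at 25 min, in percent of the substrate charged, after spring

- autumn: doubling the saturation concentration of gas phase, all else as stated
- spring: doubling the transfer coefficient of the gas phase, all else as stated

- at the start none of the gas is dissolved
- what may be going on: dissolved gas -> decomposed reagent; substrate + dissolved gas <-> target; gas phase <-> dissolved gas; dissolved gas + target -> over-reacted product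

We read Wednesday's table from its lower rows. Between 8.00 min and 12.0 min substrate loses 5.8 percentage points, far more than the 0.8 points target loses, so in that flask target is being made and passed on to over-reacted product at nearly level rates.

Now we set the columns against each other. Target over substrate reads 0.236 in the first of those rows and 0.244 in the last, so the ratio reads nearly steady, and we take target in Wednesday's flask to be in a quasi-steady state, following substrate. Thursday's run reads the same way, 0.211 and then 0.215.

With a steady ratio, target falls at substrate's fractional pace. Wednesday's substrate gives 0.0205 /min, the tied decay rate, meaning the fraction of itself lost per minute. From 16.6% at 12.0 min we reckon 12.7% at 25 min.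

Autumn and spring both mean more dissolved gas, so we expect a quicker flask. Wednesday's target reads 17.4% at 8.00 min and 16.6% at 12.0 min, so its rise has ended in those readings, and we expect a quicker flask to stand further down the decline at 25 min. We commit to none, with spring a little under our figure.

The forecast gives 13% (11.5% to 14.5%), none as the best change and 11.8% after spring: “So neither helps”.

The flask gives 14.0%, and 13.6% after spring, so the choice is none. At 25 min target is made at 0.819 of the rate it is used up, each step taken net, so it is still falling. Carrying 14.0% on at the tied decay rate gives 8.39% at 50.0 min, where the flask holds 8.85%.

    dissolved gas → decomposed reagent (k = 0.0742 /min)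
    substrate + dissolved gas ⇌ target (K = 315 /M, k = 197 /M/min)
    gas phase ⇌ dissolved gas, rate k3*(csat - [dissolved gas]) (kL = 2.02 /min)
    dissolved gas + target → over-reacted product (k = 99.5 /M/min)

For the same flask left until 1.5 h, the tied decay rate takes 14.0% down to 3.69%. The computed flask holds 3.64%.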